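**Retrosynthetic overview**

- The target is two (2S,4R)-flavan units joined C4–O–C4'. In each dihydropyran ring (O1–C2–C3–C4) the C2 phenyl is 1,3-trans to the ether oxygen on C4, so both phenyls can be added last: C2–Ph and C2'–Ph come from a double decarboxylative arylation (PhBr) of a bis(chroman-2-carboxylate) 4,4'-ether, with the C4/C4' centres directing both new centres.
- C4–O–C4' comes from Ag(I)-promoted substitution of a 4-benzylthio chroman ester (half B, 5,6,7-trimethoxy; C4' set trans to the C2' ester) by a 4R chroman-4-ol ester (half A, 5-silyloxy-6,7-dimethoxy; C4–O kept with retention).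
- Each 4-hydroxychroman-2-carboxylate comes from cis-selective ketone reduction of a 4-oxochroman-2-carboxylate, made by enantioselective hydrogenation of a chromone-2-carboxylic acid; half A branches off by peri-selective 5-O-demethylation of the common chromone acid.
- Ring order: the arene rings are bought; the pyranone ring closes once, in step 2 (Claisen condensation with diethyl oxalate, then O1–C2 cyclodehydration), and serves both halves; no ring is formed afterwards.

Key step: step 13

Remark 1: the key-step precursor is reshaped in three spectator details. TIPS replaces TBS on O5, because an aryl TBS ether would not survive ester hydrolysis. It is isolated as the dicaesium salt, because a free diacid could protonate its own acid-labile bis-benzylic ether. Ring A carries its carboxylate 2,4-cis, because C4–O of the nucleophilic half is retained and C2 is planarised in step 13, so its configuration is immaterial.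

Remark 2: the ligand antipode that gives each C2 configuration in steps 4 and 8 is assumed to be assigned in a small-scale run (chiral HPLC, chiroptical correlation) before scale-up.

**Step 1**
Reactants: 1 3,4,5-trimethoxyphenol
Product: 2 1-(6-hydroxy-2,3,4-trimethoxyphenyl)ethanone
Conditions: AcOH, BF3·OEt2, 85 °C; aqueous work-up
Reagents that add atoms: acetic acid, CC(=O)O
Why: Lewis-acid-mediated Friedel–Crafts C-acylation (Fries-type, via the aryl acetate) should occur at one of the two equivalent positions ortho to the free hydroxyl, which are the only unsubstituted ring carbons.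

**Step 2**
Reactants: 2 1-(6-hydroxy-2,3,4-trimethoxyphenyl)ethanone; 3 diethyl oxalate
Product: 5 ethyl 5,6,7-trimethoxy-4-oxo-4H-chromene-2-carboxylate, via diketo ester 4 (not isolated)
Conditions: NaOEt, EtOH, reflux; then conc. HCl (cat.), EtOH, reflux
Reagents that add atoms: none
Why: Crossed Claisen condensation of the methyl ketone enolate with non-enolisable diethyl oxalate gives the 2,4-dioxo ester, whose phenol adds to the C2 ketone and dehydrates under acid to close the γ-pyranone ring (classical chromone-2-carboxylate synthesis).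

**Step 3**
Reactants: 5 ethyl 5,6,7-trimethoxy-4-oxo-4H-chromene-2-carboxylate
Product: 6 5,6,7-trimethoxy-4-oxo-4H-chromene-2-carboxylic acid
Conditions: LiOH·H2O (1.5 equiv), THF–H2O, 0 °C → rt; then 1 M HCl
Reagents that add atoms: lithium hydroxide, [Li+].[OH-]
Why: Saponification of the activated ester at low temperature should be faster than hydroxide attack on the pyranone ring, and acidification returns the acid needed as the directing group for hydrogenation.

**Step 4**
Reactants: 6 5,6,7-trimethoxy-4-oxo-4H-chromene-2-carboxylic acid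
Product: 8 methyl (2S)-5,6,7-trimethoxy-4-oxochroman-2-carboxylate, via (2S)-keto acid 7 (not isolated)
Conditions: H2 (30 bar), [Rh(cod)2]BF4 (1 mol %), Josiphos-type bisphosphine (antipode giving 2S), MeOH, 30 °C; then TMSCHN2, PhMe–MeOH, 0 °C
Reagents that add atoms: (trimethylsilyl)diazomethane, C[Si](C)(C)C=[N+]=[N-]
Why: Carboxylate-directed Rh(I)–bisphosphine asymmetric hydrogenation of a chromone-2-carboxylic acid adds H2 syn across C2=C3 from the ligand-selected face, which sets C2 (S) and leaves the ketone alone, and TMSCHN2 then methylates the acid without base, so the β-aryloxy ketone cannot racemise by retro-oxa-Michael opening.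

**Step 5**
Reactants: 8 methyl (2S)-5,6,7-trimethoxy-4-oxochroman-2-carboxylate
Product: 9 methyl (2S,4S)-4-hydroxy-5,6,7-trimethoxychroman-2-carboxylate (2,4-cis)
Conditions: NaBH4, CeCl3·7H2O, MeOH–THF, −40 °C; Et3N then aq. NaHCO3 quench
Reagents that add atoms: none
Why: Luche 1,2-reduction should take the electron-rich aryl ketone ahead of the α-aryloxy ester, with hydride adding axially to the half-chair that has the C2 ester equatorial, which gives the 2,4-cis alcohol as in flavanone to cis-flavan-4-ol reductions.

**Step 6**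
Reactants: 9 methyl (2S,4S)-4-hydroxy-5,6,7-trimethoxychroman-2-carboxylate
Product: 10 methyl (2S,4R)-4-(benzylsulfanyl)-5,6,7-trimethoxychroman-2-carboxylate (2,4-trans expected as major C4 epimer; both epimers usable)
Conditions: BnSH (5 equiv), CSA (5 mol %), 4 Å MS, CH2Cl2, 0 °C
Reagents that add atoms: phenylmethanethiol, SCc1ccccc1
Why: Acid-catalysed SN1 thiolysis of the readily ionised 2,4,6-trioxygenated benzylic alcohol (the reaction used to cap flavan-4-yl cations in tannin thiolysis) installs a leaving group that only a soft thiophile activates, and the C4 configuration is irrelevant because C4 is re-ionised in step 11.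

**Step 7**
Reactants: 6 5,6,7-trimethoxy-4-oxo-4H-chromene-2-carboxylic acid
Product: 11 5-hydroxy-6,7-dimethoxy-4-oxo-4H-chromene-2-carboxylic acid
Conditions: BCl3 (3 equiv), CH2Cl2, −20 °C → rt; then H2O
Reagents that add atoms: none
Why: BCl3 chelates between the C4 carbonyl and O5, so only the peri methyl ether should be cleaved (chelation-controlled demethylation of 5-methoxychromones), and the carboxyl group is regenerated from its acyloxyborane on aqueous work-up.

**Step 8**
Reactants: 11 5-hydroxy-6,7-dimethoxy-4-oxo-4H-chromene-2-carboxylic acid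
Product: 13 methyl (2R)-5-hydroxy-6,7-dimethoxy-4-oxochroman-2-carboxylate, via (2R)-keto acid 12 (not isolated)
Conditions: H2 (30 bar), [Rh(cod)2]BF4 (1 mol %), Josiphos-type bisphosphine (antipode opposite to step 4), MeOH, 30 °C; then TMSCHN2 (1.1 equiv), PhMe–MeOH, 0 °C
Reagents that add atoms: (trimethylsilyl)diazomethane, C[Si](C)(C)C=[N+]=[N-]
Why: The same carboxylate-directed asymmetric hydrogenation with the other ligand antipode sets C2 (R), and the hydrogen-bonded 5-OH is inert to TMSCHN2 at 0 °C, so only the acid is methylated.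

**Step 9**
Reactants: 13 methyl (2R)-5-hydroxy-6,7-dimethoxy-4-oxochroman-2-carboxylate
Product: 14 methyl (2R)-6,7-dimethoxy-4-oxo-5-[(triisopropylsilyl)oxy]chroman-2-carboxylate
Conditions: TIPSOTf, 2,6-lutidine, CH2Cl2, −40 → 0 °C
Reagents that add atoms: triisopropylsilyl trifluoromethanesulfonate, CC(C)[Si](OS(=O)(=O)C(F)(F)F)(C(C)C)C(C)C
Why: A silyl triflate with a hindered pyridine base silylates the chelated phenol without enolising the ketone or opening the ring, so C2 is untouched, and the hindered TIPS ether is chosen for stability to hydroxide and carboxylate in steps 12 and 13.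

**Step 10**
Reactants: 14 methyl (2R)-6,7-dimethoxy-4-oxo-5-[(triisopropylsilyl)oxy]chroman-2-carboxylate
Product: 15 methyl (2R,4R)-4-hydroxy-6,7-dimethoxy-5-[(triisopropylsilyl)oxy]chroman-2-carboxylate (2,4-cis)
Conditions: NaBH4, CeCl3·7H2O, MeOH–THF, −40 °C; Et3N then aq. NaHCO3 quench
Reagents that add atoms: none
Why: Luche reduction as in step 5 delivers hydride axially to the (2R)-ketone and gives the 2,4-cis alcohol, which fixes C4 as R (the configuration kept to the target), while the low temperature guards against ester reduction and O-to-O silyl migration.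

**Step 11**
Reactants: 15 methyl (2R,4R)-4-hydroxy-6,7-dimethoxy-5-[(triisopropylsilyl)oxy]chroman-2-carboxylate; 10 methyl (2S,4R)-4-(benzylsulfanyl)-5,6,7-trimethoxychroman-2-carboxylate (1.3 equiv)
Product: 16 methyl (2R,4R)-4-{[(2S,4R)-2-(methoxycarbonyl)-5,6,7-trimethoxychroman-4-yl]oxy}-6,7-dimethoxy-5-[(triisopropylsilyl)oxy]chroman-2-carboxylate
Conditions: AgOTf (1.5 equiv), DTBMP (2 equiv), 4 Å MS, CH2Cl2, −40 → 0 °C, dark
Reagents that add atoms: none
Why: Soft Ag(I) ionises only the C4'–S bond of 10 (the free alcohol 15 is not activated in the buffered medium), and the 2,4,6-trioxygenated benzylic cation is attacked by the hydroxyl of 15 along the pseudoaxial trajectory anti to the equatorial C2' ester, which should give the 2',4'-trans (4'R) ether while C4 of 15 stays R (SN1 etherification by thiophilic activation, as used to generate flavan-4-yl cations from 4-thioethers).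

**Step 12**
Reactants: 16 the diester ether from step 11
Product: 17 dicaesium (2R,4R)-4-{[(2S,4R)-2-carboxylato-5,6,7-trimethoxychroman-4-yl]oxy}-6,7-dimethoxy-5-[(triisopropylsilyl)oxy]chroman-2-carboxylate
Conditions: CsOH·H2O (2.0 equiv), THF–H2O, 0 °C; freeze-dry
Reagents that add atoms: caesium hydroxide, [Cs+].[OH-]
Why: Saponification of the activated α-aryloxy methyl esters is fast at 0 °C and should leave the hindered aryl TIPS ether and the base-stable bis-benzylic ether intact, and any C2 epimerisation is without consequence.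

**Step 13**
Reactants: 17 the dicaesium dicarboxylate from step 12; 18 bromobenzene (6 equiv)
Product: 21 5-O-TIPS-beilschmieflavonoid B, via ring-A monophenyl monocarboxylate 19 (not isolated), via ring-B monophenyl monocarboxylate 20 (not isolated)
Conditions: [Ir{dF(CF3)ppy}2(dtbbpy)]PF6 (2 mol %), NiCl2·glyme (20 mol %), dtbbpy (20 mol %), DMF, blue LEDs (450 nm), 25 °C, Ar
Reagents that add atoms: none
Why: Excited Ir(III) oxidises each caesium carboxylate, loss of CO2 leaves a planar α-aryloxy radical at C2 (and C2'), Ni(0)(dtbbpy) adds PhBr, the Ni(II)–phenyl species traps the radical and Ni(III) reductively eliminates to form C2–Ph, with Ir(II) returning nickel to Ni(0). The closest known reaction type is the nickel–photoredox decarboxylative sp3–sp2 coupling of cyclic and acyclic α-alkoxy carboxylic acids with aryl bromides, here run twice in one flask. No ring is closed; two C(sp3)–C(sp2) bonds and two stereocentres are made. Both C2 configurations are set by substrate control: peri strain with the C5 substituent (OTIPS or OMe) keeps the bulky 4-O-chromanyl group pseudoaxial, so the nickel–phenyl fragment should bind and deliver phenyl on the face anti to C4–O, giving the 2,4-trans (2S) flavan in each ring whatever the configuration of the lost carboxylate. The step needs this facial preference at both radicals and capture by nickel ahead of hydrogen-atom transfer or reduction of the radical; the first rests on the pseudoaxial ether substituent and on reversible radical capture that favours the equatorial-phenyl product, the second on the high nickel loading and excess PhBr.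

**Step 14**
Reactants: 21 5-O-TIPS-beilschmieflavonoid B
Product: 22 beilschmieflavonoid B
Conditions: TBAF, AcOH (1:1, 1.5 equiv), THF, 0 °C → rt
Reagents that add atoms: none
Why: Fluoride cleaves the aryl O–Si bond and acetic acid protonates the phenoxide at once, so the ether sees neither strong acid (to which C4–O–C4' is labile) nor free phenoxide (ortho-quinone methide formation), and no stereocentre is touched.

**Compound list**

1 | 3,4,5-trimethoxyphenol | COc1cc(O)cc(OC)c1OC | starting material
2 | 1-(6-hydroxy-2,3,4-trimethoxyphenyl)ethanone | CC(=O)c1c(O)cc(OC)c(OC)c1OC | intermediate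
3 | diethyl oxalate | CCOC(=O)C(=O)OCC | starting material
4 | ethyl 4-(6-hydroxy-2,3,4-trimethoxyphenyl)-2,4-dioxobutanoate | CCOC(=O)C(=O)CC(=O)c1c(O)cc(OC)c(OC)c1OC | intermediate (not isolated)
5 | ethyl 5,6,7-trimethoxy-4-oxo-4H-chromene-2-carboxylate | CCOC(=O)c1cc(=O)c2c(OC)c(OC)c(OC)cc2o1 | intermediate
6 | 5,6,7-trimethoxy-4-oxo-4H-chromene-2-carboxylic acid | OC(=O)c1cc(=O)c2c(OC)c(OC)c(OC)cc2o1 | intermediate
7 | (2S)-5,6,7-trimethoxy-4-oxochroman-2-carboxylic acid | O=C1C[C@@H](C(=O)O)Oc2cc(OC)c(OC)c(OC)c21 | intermediate (not isolated)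
8 | methyl (2S)-5,6,7-trimethoxy-4-oxochroman-2-carboxylate | O=C1C[C@@H](C(=O)OC)Oc2cc(OC)c(OC)c(OC)c21 | intermediate
9 | methyl (2S,4S)-4-hydroxy-5,6,7-trimethoxychroman-2-carboxylate | O[C@H]1C[C@@H](C(=O)OC)Oc2cc(OC)c(OC)c(OC)c21 | intermediate
10 | methyl (2S,4R)-4-(benzylsulfanyl)-5,6,7-trimethoxychroman-2-carboxylate | c1ccc(cc1)CS[C@@H]1C[C@@H](C(=O)OC)Oc2cc(OC)c(OC)c(OC)c21 | intermediate
11 | 5-hydroxy-6,7-dimethoxy-4-oxo-4H-chromene-2-carboxylic acid | OC(=O)c1cc(=O)c2c(O)c(OC)c(OC)cc2o1 | intermediate
12 | (2R)-5-hydroxy-6,7-dimethoxy-4-oxochroman-2-carboxylic acid | COc1cc2c(c(O)c1OC)C(=O)C[C@H](C(=O)O)O2 | intermediate (not isolated)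
13 | methyl (2R)-5-hydroxy-6,7-dimethoxy-4-oxochroman-2-carboxylate | COc1cc2c(c(O)c1OC)C(=O)C[C@H](C(=O)OC)O2 | intermediate
14 | methyl (2R)-6,7-dimethoxy-4-oxo-5-[(triisopropylsilyl)oxy]chroman-2-carboxylate | COc1cc2c(c(O[Si](C(C)C)(C(C)C)C(C)C)c1OC)C(=O)C[C@H](C(=O)OC)O2 | intermediate
15 | methyl (2R,4R)-4-hydroxy-6,7-dimethoxy-5-[(triisopropylsilyl)oxy]chroman-2-carboxylate | COc1cc2c(c(O[Si](C(C)C)(C(C)C)C(C)C)c1OC)[C@H](O)C[C@H](C(=O)OC)O2 | intermediate
16 | diester ether: ring A (2R,4R), ring B (2S,4R), C4–O–C4' linked | COc1cc2c(c(O[Si](C(C)C)(C(C)C)C(C)C)c1OC)[C@H](O[C@@H]1C[C@@H](C(=O)OC)Oc3cc(OC)c(OC)c(OC)c31)C[C@H](C(=O)OC)O2 | intermediate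
17 | dicaesium dicarboxylate of 16 (key-step precursor) | COc1cc2c(c(O[Si](C(C)C)(C(C)C)C(C)C)c1OC)[C@H](O[C@@H]1C[C@@H](C(=O)[O-])Oc3cc(OC)c(OC)c(OC)c31)C[C@H](C(=O)[O-])O2.[Cs+].[Cs+] | intermediate
18 | bromobenzene | Brc1ccccc1 | starting material
19 | ring-A monophenyl monocarboxylate (caesium salt; ring B still (2S)-carboxylate) | COc1cc2c(c(O[Si](C(C)C)(C(C)C)C(C)C)c1OC)[C@H](O[C@@H]1C[C@@H](C(=O)[O-])Oc3cc(OC)c(OC)c(OC)c31)C[C@@H](c1ccccc1)O2.[Cs+] | intermediate (not isolated)
20 | ring-B monophenyl monocarboxylate (caesium salt; ring A still (2R)-carboxylate) | COc1cc2c(c(O[Si](C(C)C)(C(C)C)C(C)C)c1OC)[C@H](O[C@@H]1C[C@@H](c3ccccc3)Oc3cc(OC)c(OC)c(OC)c31)C[C@H](C(=O)[O-])O2.[Cs+] | intermediate (not isolated)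
21 | 5-O-TIPS-beilschmieflavonoid B | COc1cc2c(c(O[Si](C(C)C)(C(C)C)C(C)C)c1OC)[C@H](O[C@@H]1C[C@@H](c3ccccc3)Oc3cc(OC)c(OC)c(OC)c31)C[C@@H](c1ccccc1)O2 | intermediate
22 | beilschmieflavonoid B | COc1cc2c(c(O)c1OC)[C@H](O[C@@H]1C[C@@H](c3ccccc3)Oc3cc(OC)c(OC)c(OC)c31)C[C@@H](c1ccccc1)O2 | target

**Step count**

Total: 14 steps. Longest linear sequence: 11 steps (1, 2, 3, 7, 8, 9, 10, 11, 12, 13, 14).

**Steps most likely to fail**

1. Step 13 (key step). The C2 radicals may be lost to hydrogen-atom transfer (a 1,5-shift of the benzylic ether hydrogen across C4–O–C4', or abstraction from solvent) or to reduction. The excited iridium complex may oxidise the tetra-oxygenated arene rings instead of the carboxylates. Facial selectivity at one radical may erode, so that 2,4-cis epimers accumulate.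
Fallback: nickel-catalysed decarboxylative arylation of redox-active esters with an arylzinc reagent, which needs no light and no photo-oxidant. It sets out from 17, which with N-hydroxyphthalimide and EDC·HCl (DMAP cat., CH2Cl2, 0 °C) gives the bis(N-acyloxyphthalimide) F1. NiCl2·glyme/dtbbpy and PhZnCl·LiCl (THF–DMF, rt) then fragment each ester reductively to the same C2 radical and transfer phenyl from nickel, by way of the ring-A monophenyl mono-ester F2 and the ring-B monophenyl mono-ester F3. The sequence returns to the route at 21.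

2. Step 11 (etherification). The cation from 10 may lose a C3 proton to the hindered base (2H-chromene formation). It may be captured at the nucleophilic C8 carbon of either arene (Friedel–Crafts C–C coupling). It may also be attacked with poor facial selectivity.
Fallback: thermodynamically controlled, acid-catalysed dehydrative etherification, in which both C4 centres are relayed from C2 and elimination is reversible. It sets out from 11 and 9 and returns to the route at 21.
   - Acid 11 is hydrogenated with the ligand antipode of step 4 and methylated, giving via the (2S)-keto acid F4 (not isolated) the (2S)-keto ester F5.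
   - Silylation as in step 9 gives the silyl ether F6, and Luche reduction gives the (2S,4S)-alcohol F7.
   - F7 and an excess of 9 (4 equiv) are equilibrated with CSA (5 mol %) over 4 Å sieves in CH2Cl2 at 0 °C. Both alcohols ionise and each cation is captured trans to its ester, so the mixed ether should settle as the 2,4-trans/2',4'-trans diester F8. Its share is statistical; excess 9 and its self-condensation products are returned to the equilibration.
   - CsOH as in step 12 gives the dicaesium salt F9. The conditions of step 13 then lead, via 19 and the ring-B monophenyl monocarboxylate F10, back to 21.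

3. Step 8 (asymmetric hydrogenation of the phenolic chromone acid; step 4 is exposed in the same way to a lesser degree). The chelating 5-hydroxy-4-oxo unit may slow or misdirect the rhodium catalyst, giving low conversion or low enantiomeric purity at C2.
Fallback: catalyst-controlled ketone transfer hydrogenation with kinetic resolution (known for 2-substituted chroman-4-ones) instead of alkene hydrogenation. It sets out from 11, which is methylated (TMSCHN2) to the chromone methyl ester F11 and silylated (TIPSOTf, 2,6-lutidine) to the silyloxychromone ester F12. H2 (1 atm) over Pd–C in EtOAc saturates C2=C3 to the racemic keto ester F13. RuCl(p-cymene)[(R,R)-TsDPEN] with HCO2Na in water–EtOAc should then reduce the matched (2R)-enantiomer to the 4R cis-alcohol, returning to the route at 15. The slower-reacting enantiomer of the ketone is recovered, racemised with base (retro-oxa-Michael/oxa-Michael) and recycled.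

**Further compounds**

F1 | step 13 | bis(1,3-dioxoisoindolin-2-yl) diester of the diacid of 17 | COc1cc2c(c(O[Si](C(C)C)(C(C)C)C(C)C)c1OC)[C@H](O[C@@H]1C[C@@H](C(=O)ON3C(=O)c4ccccc4C3=O)Oc3cc(OC)c(OC)c(OC)c31)C[C@H](C(=O)ON1C(=O)c3ccccc3C1=O)O2
F2 | step 13 | ring-A monophenyl, ring-B N-acyloxyphthalimide | COc1cc2c(c(O[Si](C(C)C)(C(C)C)C(C)C)c1OC)[C@H](O[C@@H]1C[C@@H](C(=O)ON3C(=O)c4ccccc4C3=O)Oc3cc(OC)c(OC)c(OC)c31)C[C@@H](c1ccccc1)O2
F3 | step 13 | ring-B monophenyl, ring-A N-acyloxyphthalimide | COc1cc2c(c(O[Si](C(C)C)(C(C)C)C(C)C)c1OC)[C@H](O[C@@H]1C[C@@H](c3ccccc3)Oc3cc(OC)c(OC)c(OC)c31)C[C@H](C(=O)ON1C(=O)c3ccccc3C1=O)O2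
F4 | step 11 | (2S)-5-hydroxy-6,7-dimethoxy-4-oxochroman-2-carboxylic acid | COc1cc2c(c(O)c1OC)C(=O)C[C@@H](C(=O)O)O2
F5 | step 11 | methyl (2S)-5-hydroxy-6,7-dimethoxy-4-oxochroman-2-carboxylate | COc1cc2c(c(O)c1OC)C(=O)C[C@@H](C(=O)OC)O2
F6 | step 11 | methyl (2S)-6,7-dimethoxy-4-oxo-5-[(triisopropylsilyl)oxy]chroman-2-carboxylate | COc1cc2c(c(O[Si](C(C)C)(C(C)C)C(C)C)c1OC)C(=O)C[C@@H](C(=O)OC)O2
F7 | step 11 | methyl (2S,4S)-4-hydroxy-6,7-dimethoxy-5-[(triisopropylsilyl)oxy]chroman-2-carboxylate | COc1cc2c(c(O[Si](C(C)C)(C(C)C)C(C)C)c1OC)[C@@H](O)C[C@@H](C(=O)OC)O2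
F8 | step 11 | diester ether, ring A (2S,4R), ring B (2S,4R) | COc1cc2c(c(O[Si](C(C)C)(C(C)C)C(C)C)c1OC)[C@H](O[C@@H]1C[C@@H](C(=O)OC)Oc3cc(OC)c(OC)c(OC)c31)C[C@@H](C(=O)OC)O2
F9 | step 11 | dicaesium dicarboxylate of F8 | COc1cc2c(c(O[Si](C(C)C)(C(C)C)C(C)C)c1OC)[C@H](O[C@@H]1C[C@@H](C(=O)[O-])Oc3cc(OC)c(OC)c(OC)c31)C[C@@H](C(=O)[O-])O2.[Cs+].[Cs+]
F10 | step 11 | ring-B monophenyl monocarboxylate with ring-A (2S)-carboxylate (caesium salt) | COc1cc2c(c(O[Si](C(C)C)(C(C)C)C(C)C)c1OC)[C@H](O[C@@H]1C[C@@H](c3ccccc3)Oc3cc(OC)c(OC)c(OC)c31)C[C@@H](C(=O)[O-])O2.[Cs+]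
F11 | step 8 | methyl 5-hydroxy-6,7-dimethoxy-4-oxo-4H-chromene-2-carboxylate | COC(=O)c1cc(=O)c2c(O)c(OC)c(OC)cc2o1
F12 | step 8 | methyl 6,7-dimethoxy-4-oxo-5-[(triisopropylsilyl)oxy]-4H-chromene-2-carboxylate | COC(=O)c1cc(=O)c2c(O[Si](C(C)C)(C(C)C)C(C)C)c(OC)c(OC)cc2o1
F13 | step 8 | racemic methyl 6,7-dimethoxy-4-oxo-5-[(triisopropylsilyl)oxy]chroman-2-carboxylate | COc1cc2c(c(O[Si](C(C)C)(C(C)C)C(C)C)c1OC)C(=O)CC(C(=O)OC)O2
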